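**Plan**
1. Retrosynthetic cuts, in order: the aryl–C(=O)Ph bond, then the C(CH3)2–CH2 bond of the cyclopentane, then the aryl–CH bond.
2. Enabling feature: in the cyclopentane the quaternary C(CH3)2 lies between CH(aryl) and the ring CH2, and CH(isopropenyl) is 1,3-trans to CH(aryl). Re-inserting one geminal methyl carbon as a C=O between C(CH3) and CH2 gives a 2-chloro-2-methyl-3-aryl-5-isopropenylcyclohexanone, which is an aryl adduct of (R)-carvone. All ten terpenoid carbons of the target are therefore the ten carbons of carvone.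
3. Forward: tris-MOM phloroglucinol is added as its cuprate to (R)-carvone (six-membered ring with the aryl group in place), and the silyl enol ether is chlorinated. A Favorskii contraction then closes the cyclopentane and creates the quaternary carbon. CO2Me is taken down to CH3, the arene is benzoylated and the MOM groups are removed.
4. Stereochemistry: the isopropenyl-bearing carbon comes from (R)-carvone. The aryl-bearing carbon is set by cuprate attack anti to the isopropenyl group (3,5-trans). The transient quaternary stereocentre ends as C(CH3)2, so its epimers converge.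

Key step: step 4

Remark: the configuration at C-2 of 7 and at C-1 of 8 to 12 is left open in names and SMILES because that carbon becomes C(CH3)2; the phenols are carried as methoxymethyl (MOM) ethers.

**Step 1**
Reactants: 1 phloroglucinol
Product: 2 1,3,5-tris(methoxymethoxy)benzene
Conditions: NaH, DMF, 0 °C; MOMCl, 0 °C to rt
Reagents that add atoms: chloromethyl methyl ether, COCCl
Why: Williamson O-alkylation of the phenoxide with the hard chloromethyl ether should favour O- over C-alkylation and gives an arene whose MOM groups later direct both lithiations.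

**Step 2**
Reactants: 2 1,3,5-tris(methoxymethoxy)benzene; 3 (R)-(−)-carvone
Product: 6 trimethylsilyl enol ether of (3R,5R)-2-methyl-5-(prop-1-en-2-yl)-3-[2,4,6-tris(methoxymethoxy)phenyl]cyclohexanone, via aryllithium 4 (not isolated), via lithium diarylcuprate 5 (not isolated)
Conditions: 2 (2.4 equiv), nBuLi, THF, 0 °C; CuI, −40 °C; TMSCl then 3, −78 to −20 °C; Et3N, aq. NH4Cl/NH3 work-up
Reagents that add atoms: chlorotrimethylsilane, C[Si](C)(C)Cl
Why: Directed ortho-lithiation between two MOM ethers and a TMSCl-accelerated Gilman cuprate conjugate addition (precedented for 2,6-dialkoxyaryl cuprates on cyclohexenones and for cuprates on carvone) should deliver the aryl group to C-3 by axial attack anti to the C-5 isopropenyl group, which sets the 3,5-trans relation, while silylation fixes the enolate regiochemistry at C-1/C-2.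

**Step 3**
Reactants: 6 trimethylsilyl enol ether
Product: 7 (3S,5R)-2-chloro-2-methyl-5-(prop-1-en-2-yl)-3-[2,4,6-tris(methoxymethoxy)phenyl]cyclohexan-1-one (C-2 epimers)
Conditions: NCS, NaHCO3, THF, −20 to 0 °C
Reagents that add atoms: N-chlorosuccinimide, O=C1CCC(=O)N1Cl
Why: Electrophilic α-chlorination of a silyl enol ether is regiospecific for C-2, and the enol ether should react well before the arene or the isopropenyl group at low temperature; the new C-2 stereocentre needs no control.

**Step 4**
Reactants: 7 α-chloroketone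
Product: 9 methyl (2S,4R)-1-methyl-4-(prop-1-en-2-yl)-2-[2,4,6-tris(methoxymethoxy)phenyl]cyclopentane-1-carboxylate (C-1 epimers), via cyclopropanone 8 (not isolated)
Conditions: NaOMe (3 equiv), Et2O, 0 °C to reflux
Reagents that add atoms: sodium methoxide, [Na+].[O-]C
Why: Methoxide can enolise 7 only toward C-6 (C-2 is fully substituted), and the enolate expels the tertiary chloride from C-2 (internal displacement, or ionisation to the 2-oxyallyl species and disrotatory closure) to give cyclopropanone 8, whose new C-2–C-6 bond is the C(CH3)2–CH2 bond of the target cyclopentane. Methoxide then adds to the strained carbonyl and the hemiketal alkoxide breaks the C-6–C(=O) bond, because this releases a secondary and not a tertiary carbanion, so the carboxyl carbon stays on the quaternary carbon and the former C-6 is protonated to CH2. This is the Favorskii rearrangement, with the contractions of 2-chloro-2-methylcyclohexanone to methyl 1-methylcyclopentanecarboxylate and of pulegone dibromide to pulegenic esters as closest analogues. The closure is 3-exo-tet (enolate carbon onto the C–Cl carbon) and at the same stroke creates the five-membered ring of the bicyclo[3.1.0]hexanone, the carbonyl carbon serving as a one-atom tether so that no 5-endo closure is required. The only new stereocentre, C-1 of 9, is left uncontrolled because it becomes C(CH3)2, so both C-2 epimers of 7 converge, while the aryl- and isopropenyl-bearing carbons are β to the carbonyl and cannot epimerise. The step needs cyclopropanone formation to outrun dehydrochlorination and methanolysis and needs regioselective ring opening; the tertiary carbonyl-aligned C–Cl bond, NaOMe suspended in ether in place of methanol solution, and the carbanion-stability preference should secure these.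

**Step 5**
Reactants: 9 methyl ester
Product: 11 (2S,4R)-1-methyl-4-(prop-1-en-2-yl)-2-[2,4,6-tris(methoxymethoxy)phenyl]cyclopentane-1-carbaldehyde (C-1 epimers), via aluminium hemiacetal 10 (not isolated)
Conditions: iBu2AlH (1.2 equiv), toluene, −78 °C; MeOH, aq. potassium sodium tartrate
Reagents that add atoms: none
Why: Partial reduction of a hindered ester with diisobutylaluminium hydride should stop at the tetrahedral aluminium hemiacetal at −78 °C, which releases the neopentyl aldehyde only on work-up.

**Step 6**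
Reactants: 11 aldehyde
Product: 13 2-[(1R,4R)-2,2-dimethyl-4-(prop-1-en-2-yl)cyclopentyl]-1,3,5-tris(methoxymethoxy)benzene, via hydrazone 12 (not isolated)
Conditions: N2H4·H2O, KOH, diethylene glycol, 120 °C then 200 °C, under N2
Reagents that add atoms: none
Why: Wolff–Kishner reduction (Huang-Minlon procedure) of a non-enolisable neopentyl aldehyde should turn CHO into CH3, which erases the C-1 stereocentre, while the MOM ethers and the isolated alkene tolerate base.

**Step 7**
Reactants: 13 arylcyclopentane; 14 N-methoxy-N-methylbenzamide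
Product: 17 {3-[(1R,4R)-2,2-dimethyl-4-(prop-1-en-2-yl)cyclopentyl]-2,4,6-tris(methoxymethoxy)phenyl}(phenyl)methanone, via aryllithium 15 (not isolated), via lithium tetrahedral adduct 16 (not isolated)
Conditions: nBuLi (1.3 equiv), THF, 0 °C; 14, −78 °C to rt; aq. NH4Cl
Reagents that add atoms: none
Why: Directed ortho-metalation should remove the ring hydrogen flanked by two MOM ethers (the two free positions are equivalent by rotation about the aryl–cyclopentyl bond), and acylation with the Weinreb amide stops at the ketone because the chelated adduct 16 survives until work-up.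

**Step 8**
Reactants: 17 tris-MOM benzophenone
Product: 18 {3-[(1R,4R)-2,2-dimethyl-4-(prop-1-en-2-yl)cyclopentyl]-2,4,6-trihydroxyphenyl}(phenyl)methanone (CNP0143418.1)
Conditions: ZnBr2 (4 equiv), nPrSH (8 equiv), CH2Cl2, 0 °C
Reagents that add atoms: none
Why: Lewis-acid-assisted thiol transacetalisation should cleave the three aryl MOM ethers quickly without protic acid, which spares the isopropenyl group from protonation (hydration or double-bond migration).

**Compound list**
1 | benzene-1,3,5-triol (phloroglucinol) | Oc1cc(O)cc(O)c1 | starting material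
2 | 1,3,5-tris(methoxymethoxy)benzene | COCOc1cc(OCOC)cc(OCOC)c1 | intermediate
3 | (R)-(−)-carvone, (5R)-2-methyl-5-(prop-1-en-2-yl)cyclohex-2-en-1-one | C=C(C)[C@@H]1CC=C(C)C(=O)C1 | starting material
4 | [2,4,6-tris(methoxymethoxy)phenyl]lithium | [Li]c1c(OCOC)cc(OCOC)cc1OCOC | intermediate
5 | lithium bis[2,4,6-tris(methoxymethoxy)phenyl]cuprate, Ar2CuLi | [Li+].COCOc1cc(OCOC)cc(OCOC)c1[Cu-]c1c(OCOC)cc(OCOC)cc1OCOC | intermediate
6 | trimethyl{[(3R,5R)-2-methyl-5-(prop-1-en-2-yl)-3-[2,4,6-tris(methoxymethoxy)phenyl]cyclohex-1-en-1-yl]oxy}silane (aryl and isopropenyl trans) | C=C(C)[C@@H]1C[C@@H](c2c(OCOC)cc(OCOC)cc2OCOC)C(C)=C(O[Si](C)(C)C)C1 | intermediate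
7 | (3S,5R)-2-chloro-2-methyl-5-(prop-1-en-2-yl)-3-[2,4,6-tris(methoxymethoxy)phenyl]cyclohexan-1-one, C-2 epimers | C=C(C)[C@@H]1C[C@@H](c2c(OCOC)cc(OCOC)cc2OCOC)C(C)(Cl)C(=O)C1 | intermediate
8 | (2S,4R)-1-methyl-4-(prop-1-en-2-yl)-2-[2,4,6-tris(methoxymethoxy)phenyl]bicyclo[3.1.0]hexan-6-one, ring-fusion face open | C=C(C)[C@@H]1C[C@@H](c2c(OCOC)cc(OCOC)cc2OCOC)C2(C)C(=O)C12 | intermediate
9 | methyl (2S,4R)-1-methyl-4-(prop-1-en-2-yl)-2-[2,4,6-tris(methoxymethoxy)phenyl]cyclopentane-1-carboxylate, C-1 epimers | C=C(C)[C@@H]1C[C@@H](c2c(OCOC)cc(OCOC)cc2OCOC)C(C)(C(=O)OC)C1 | intermediate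
10 | diisobutylaluminium hemiacetal of ester 9 | C=C(C)[C@@H]1C[C@@H](c2c(OCOC)cc(OCOC)cc2OCOC)C(C)(C(OC)O[Al](CC(C)C)CC(C)C)C1 | intermediate
11 | (2S,4R)-1-methyl-4-(prop-1-en-2-yl)-2-[2,4,6-tris(methoxymethoxy)phenyl]cyclopentane-1-carbaldehyde, C-1 epimers | C=C(C)[C@@H]1C[C@@H](c2c(OCOC)cc(OCOC)cc2OCOC)C(C)(C=O)C1 | intermediate
12 | hydrazone of aldehyde 11 | C=C(C)[C@@H]1C[C@@H](c2c(OCOC)cc(OCOC)cc2OCOC)C(C)(C=NN)C1 | intermediate
13 | 2-[(1R,4R)-2,2-dimethyl-4-(prop-1-en-2-yl)cyclopentyl]-1,3,5-tris(methoxymethoxy)benzene | C=C(C)[C@@H]1C[C@@H](c2c(OCOC)cc(OCOC)cc2OCOC)C(C)(C)C1 | intermediate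
14 | N-methoxy-N-methylbenzamide | CON(C)C(=O)c1ccccc1 | starting material
15 | {3-[(1R,4R)-2,2-dimethyl-4-(prop-1-en-2-yl)cyclopentyl]-2,4,6-tris(methoxymethoxy)phenyl}lithium | C=C(C)[C@@H]1C[C@@H](c2c(OCOC)cc(OCOC)c([Li])c2OCOC)C(C)(C)C1 | intermediate
16 | lithium alkoxide of the tetrahedral adduct of 15 with 14 | C=C(C)[C@@H]1C[C@@H](c2c(OCOC)cc(OCOC)c(C(O[Li])(N(C)OC)c3ccccc3)c2OCOC)C(C)(C)C1 | intermediate
17 | {3-[(1R,4R)-2,2-dimethyl-4-(prop-1-en-2-yl)cyclopentyl]-2,4,6-tris(methoxymethoxy)phenyl}(phenyl)methanone | C=C(C)[C@@H]1C[C@@H](c2c(OCOC)cc(OCOC)c(C(=O)c3ccccc3)c2OCOC)C(C)(C)C1 | intermediate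
18 | {3-[(1R,4R)-2,2-dimethyl-4-(prop-1-en-2-yl)cyclopentyl]-2,4,6-trihydroxyphenyl}(phenyl)methanone | C=C(C)[C@@H]1C[C@@H](c2c(O)cc(O)c(C(=O)c3ccccc3)c2O)C(C)(C)C1 | target

**Step count**
Total steps: 8. Longest linear sequence: 8 steps (1 to 18; carvone 3 enters at step 2 and amide 14 at step 7).

**Steps most likely to fail**

Step 4 (key step). Dehydrochlorination toward the benzylic C-3 or the methyl group, or capture of the oxyallyl species by methoxide, may outpace cyclopropanone closure. The fallback sets out from 6 and comes back at 13, replacing steps 3 to 6. MeLi (THF, 0 °C) cleaves the silyl enol ether and MeI/DMPU methylates the lithium enolate to give (3S,5R)-2,2-dimethyl-5-(prop-1-en-2-yl)-3-[2,4,6-tris(methoxymethoxy)phenyl]cyclohexan-1-one F1. LiN(SiMe3)2 and CF3CO2CH2CF3 give the 6-trifluoroacetyl ketone F2, which MsN3/Et3N converts into the 6-diazo ketone F3. Irradiation (350 nm, THF/H2O, NaHCO3) should bring about a Wolff ring contraction in which the C(CH3)2 carbon migrates to the carbene carbon, forming the same ring bond and giving the cyclopentanecarboxylic acid F4. Its Barton ester F5 (2-mercaptopyridine N-oxide, DCC) is photolysed with tBuSH to give 13. In this variant the second methyl comes from MeI and the old carbonyl carbon leaves as CO2.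

Step 2. Transfer of the doubly ortho-substituted aryl group to the α-methylated enone may be slow, so that enolisation of carvone or 1,2-addition takes over. The fallback sets out from 3 (with aryllithium 4) and comes back at 11, replacing steps 2 to 5. Luche reduction (NaBH4, CeCl3·7H2O, MeOH) gives (1R,5R)-cis-carveol F6, and picolinic acid/DCC/DMAP gives its picolinate F7. Aryllithium 4 is transmetalated with MgBr2 to the arylmagnesium bromide F8, which with CuBr·SMe2 substitutes F7 in the anti-SN2′ mode. The aryl group enters C-3 opposite to the leaving group, which is cis to the isopropenyl group, to give the trans cyclohexene F9. mCPBA (NaHCO3, CH2Cl2, 0 °C) epoxidises the more electron-rich ring alkene to the epoxide F10. LiBr/HMPA in hot toluene should then effect the ring-contracting epoxide-to-aldehyde (Meinwald-type) rearrangement through the bromohydrin salt, the ring CH2 migrating to the methyl-bearing carbon, to give aldehyde 11.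

Step 6. Hydrazone formation at the neopentyl aldehyde may be incomplete, or the isopropenyl double bond may migrate under base at 200 °C. The fallback sets out from 11 and comes back at 13. TsNHNH2 (MeOH, rt) gives the tosylhydrazone F11. Catecholborane (CHCl3, 0 °C) followed by NaOAc·3H2O at reflux should reduce it through the diazene, with loss of sulfinate and nitrogen, to 13 without strong base or high temperature.

**Further compounds**
F1 | step 4 | (3S,5R)-2,2-dimethyl-5-(prop-1-en-2-yl)-3-[2,4,6-tris(methoxymethoxy)phenyl]cyclohexan-1-one | C=C(C)[C@@H]1C[C@@H](c2c(OCOC)cc(OCOC)cc2OCOC)C(C)(C)C(=O)C1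
F2 | step 4 | 6-(trifluoroacetyl) derivative of F1, C-6 open | C=C(C)[C@@H]1C[C@@H](c2c(OCOC)cc(OCOC)cc2OCOC)C(C)(C)C(=O)C1C(=O)C(F)(F)F
F3 | step 4 | (3S,5S)-6-diazo-2,2-dimethyl-5-(prop-1-en-2-yl)-3-[2,4,6-tris(methoxymethoxy)phenyl]cyclohexan-1-one | C=C(C)[C@@H]1C[C@@H](c2c(OCOC)cc(OCOC)cc2OCOC)C(C)(C)C(=O)C1=[N+]=[N-]
F4 | step 4 | (3R,5R)-2,2-dimethyl-5-(prop-1-en-2-yl)-3-[2,4,6-tris(methoxymethoxy)phenyl]cyclopentane-1-carboxylic acid, C-1 epimers | C=C(C)[C@@H]1C[C@@H](c2c(OCOC)cc(OCOC)cc2OCOC)C(C)(C)C1C(=O)O
F5 | step 4 | 2-thioxopyridin-1(2H)-yl ester (Barton ester) of F4 | C=C(C)[C@@H]1C[C@@H](c2c(OCOC)cc(OCOC)cc2OCOC)C(C)(C)C1C(=O)On1ccccc1=S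
F6 | step 2 | (1R,5R)-2-methyl-5-(prop-1-en-2-yl)cyclohex-2-en-1-ol (cis-carveol) | C=C(C)[C@@H]1CC=C(C)[C@H](O)C1
F7 | step 2 | (1R,5R)-2-methyl-5-(prop-1-en-2-yl)cyclohex-2-en-1-yl pyridine-2-carboxylate | C=C(C)[C@@H]1CC=C(C)[C@H](OC(=O)c2ccccn2)C1
F8 | step 2 | [2,4,6-tris(methoxymethoxy)phenyl]magnesium bromide | Br[Mg]c1c(OCOC)cc(OCOC)cc1OCOC
F9 | step 2 | 2-[(1R,5S)-2-methyl-5-(prop-1-en-2-yl)cyclohex-2-en-1-yl]-1,3,5-tris(methoxymethoxy)benzene (aryl and isopropenyl trans) | C=C(C)[C@@H]1C[C@@H](c2c(OCOC)cc(OCOC)cc2OCOC)C(C)=CC1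
F10 | step 2 | 2,3-epoxide of F9 (epoxide face open) | C=C(C)[C@@H]1C[C@@H](c2c(OCOC)cc(OCOC)cc2OCOC)C2(C)OC2C1
F11 | step 6 | 4-methylbenzenesulfonylhydrazone of aldehyde 11 | C=C(C)[C@@H]1C[C@@H](c2c(OCOC)cc(OCOC)cc2OCOC)C(C)(C=NNS(=O)(=O)c2ccc(C)cc2)C1
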